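Remark on the chemistry (assumption): the SMILES contains no stereocentre, no stereogenic double bond and no axis. The target is achiral, so "single enantiomer" is read as "the one constitution drawn", and no step has to set or preserve configuration.

Route in one sentence (test 1): a nickel-electrocatalytic, doubly decarboxylative C(sp3)–C(sp3) cross-coupling joins the tyrosyl half-ester of sebacic acid to stearic acid, both as N-hydroxyphthalimide esters, at C9–C10 of the acyl chain. This sentence does not describe the esterification of tyrosol with ready-made hexacosanoic acid that most chemists would draw first.

Test 2: the step builds the homologue-free C26 chain, the only real difficulty of the target, in one operation, with the ester and the free phenol already in place.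

## Structural features

1. The target is an ester of two unbranched parts. One is a saturated, unfunctionalised C26 acyl chain (C1 carbonyl, C2–C25 methylenes, C26 methyl). The other is a 2-arylethyl unit (O–CH2–CH2 bound to C1′ of a benzene ring that carries a free OH at C4′).
2. The para-disubstituted benzene is the only ring, and there are no stereocentres at all, adjacent or otherwise.
3. Two groups are fragile. The electron-rich phenol is oxidised far more easily than anything else in the molecule and is a competing O-nucleophile. The primary alkyl ester does not survive hydroxide, alkoxide or hard organometallic reagents.
4. The ester C–O bond itself is trivial, and the real difficulty is the chain. C26 lies outside the C12–C22 range of bulk fatty acids, its twenty-four identical methylenes offer no handle, and neighbouring homologues can hardly be removed by crystallisation or chromatography. Chain length therefore has to be set by construction, much as configuration is in other targets.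
5. A second, smaller problem is telling the aliphatic OH from the phenolic OH without protecting groups.
6. The key step exploits the featureless segment C2–C25. Any internal CH2–CH2 bond there can be formed tracelessly from two primary radicals, and the cut C9–C10 satisfies 26 = (10 − 1) + (18 − 1). C1–C9 thus comes from a C10 diacid and C10–C26 from a C18 acid, each losing one carbon by decarboxylation.
7. The ring C1′–C6′ with its C4′–OH is labile to oxidation but inert to reduction. The decarboxylative coupling is therefore placed on the cathodic, nickel-mediated side and not at an anode, and the phenol can stay free.

## Logic of the disconnections

**8 ⇒ 6 + 7 (key disconnection).**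
- Bond cut: C9–C10 of the acyl chain, a CH2–CH2 bond inside the unfunctionalised segment.
- Reason: each fragment is then an acid derivative that loses exactly one carbon by decarboxylation, and both parent acids are bulk oleochemicals.
- Gain: a C26 chain that would otherwise be bought as a rare wax acid falls into two pieces. One is a C9 piece that already carries the finished ester and the free phenol. The other is a C17 piece with no function at all. The chain length of 8 becomes a matter of counting carbons, not of purification.
- Demand: two primary radicals of like reactivity must be generated without touching an oxidisable phenol, an acidic O–H or an alkyl ester, and must be steered towards the cross product. This calls for reductive radical generation, a metal centre that collects two alkyl groups, and an excess of the cheaper partner.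

**7 ⇒ 3 + 5.**
- Bond cut: the acyl–O(N) bond of the active ester.
- Reason: 7 is an active ester and a phenol at once, hence a latent AB monomer, so it is planned as a compound made and consumed in the same flask.
- Gain: the route returns to a storable free acid.
- Demand: the activation must run without base or acyl-transfer catalyst, so that only the N–OH of 5 is acylated.

**6 ⇒ 4 + 5.**
- Bond cut: the same type of acyl–O(N) bond.
- Reason: 6 has no second function, should crystallise and is needed in excess. It is therefore prepared apart, freed from urea and dosed exactly.
- Gain: both precursors are commercial.
- Demand: only an ordinary carbodiimide coupling.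

**3 ⇒ 1 + 2.**
- Bond cut: the acyl C–O bond to the OCH2 group. This is the ester of the target itself, now formed first, on a short and soluble C10 diacid instead of a waxy C26 acid.
- Gain: both precursors are cheap commercial compounds.
- Demand: two selectivities. Aliphatic against phenolic OH in 1 is left to an enzyme whose acyl-enzyme is not attacked by phenols. One against two carboxyl groups in 2 is left to an excess of 2.

## Other disconnections considered

Alternative 1: the cut is the acyl C1–O bond, the first idea that comes to mind. The forward key step is a chemoselective acylation of the aliphatic OH of 1 with hexacosanoic acid A1. It could be run with a lipase, by Mitsunobu activation of 1, or through hexacosanoyl chloride A2 once the phenol is masked. It is one step and surely feasible, but it is exactly the route that the one-sentence test excludes. It also brings no simplification, because A1 already contains all 26 chain carbons, so the homologue-free chain is merely handed to a supplier. A1 is a minor wax acid that is poorly soluble in lipase-compatible solvents at moderate temperature. A2 would not distinguish the two OH groups of 1.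

Alternative 2: the cut is the alkyl O–CH2 bond, made through a dearomatised electrophile. 4-(2-Bromoethyl)phenol A3 would be closed by base, through participation of the para-phenoxide carbon, to spiro[2.5]octa-4,7-dien-6-one A4. The strained cyclopropane of A4 would then be opened at CH2 by A1 with rearomatisation, so the phenol is released in the bond-forming event itself. The idea is attractive mechanistically, but it joins the same two halves at the same ester function, one atom away from Alternative 1. It therefore still needs A1 and gains nothing in the chain. The phenol liberated in each turnover is itself a nucleophile for A4, so aryl ether oligomerisation competes with a poorly soluble long-chain carboxylate. It costs more steps than Alternative 1 for the same simplification.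

Alternative 3: the cut is C9=C10 as an alkene. The dec-9-enoate A5 of 1 (made with the same lipase step) would undergo cross-metathesis with octadec-1-ene A6 on a ruthenium alkylidene catalyst. This would give the hexacos-9-enoate A7, and hydrogenation of A7 would give 8. This plan passes both tests, but it is linear over three steps and needs a redox correction after the key step. Both olefins are of the same reactivity class, so the coupling is equally statistical. The decisive ground is mechanistic. Ruthenium hydride species move terminal double bonds along the chain before metathesis, which would blend C25 and C27 homologues into A7. Chain-length purity is the one quality criterion of this target, and it would be lost. The decarboxylative coupling fixes the carbon count, delivers the saturated chain directly, and has a longest linear sequence of two.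

Key step: step 3

## Steps

Step 1
Reactants: 1 tyrosol [4-(2-hydroxyethyl)phenol]; 2 sebacic acid (decanedioic acid)
Product: 3 10-[2-(4-hydroxyphenyl)ethoxy]-10-oxodecanoic acid
Conditions: 2 (4 equiv), immobilised Candida antarctica lipase B, 4 Å MS, 2-methyl-2-butanol, 55 °C; filter, evaporate, triturate with cold CH2Cl2 (excess 2 stays undissolved)
Reagents that add atoms: none
Why: Lipase-catalysed esterification; the acyl-enzyme formed from a straight-chain acid is attacked by primary aliphatic alcohols but not by phenols or by the tertiary solvent alcohol, so only the CH2OH of 1 should be acylated. The excess of 2 holds back the second esterification.

Step 2
Reactants: 4 stearic acid (octadecanoic acid); 5 N-hydroxyphthalimide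
Product: 6 1,3-dioxoisoindolin-2-yl octadecanoate
Conditions: DIC (1.1 equiv), DMAP (cat.), CH2Cl2, 0 °C to rt; recrystallisation from MeCN
Reagents that add atoms: none
Why: Steglich-type carbodiimide coupling of an unhindered fatty acid with an acidic N–OH nucleophile; 4 has no other functional group, and the product should crystallise free of the urea.

Step 3
Reactants: 3 10-[2-(4-hydroxyphenyl)ethoxy]-10-oxodecanoic acid; 5 N-hydroxyphthalimide; 6 1,3-dioxoisoindolin-2-yl octadecanoate
Product: 8 2-(4-hydroxyphenyl)ethyl hexacosanoate, via redox-active ester 7 (not isolated)
Conditions: (i) 5 (1.0 equiv), DIC (1.0 equiv), THF–CH2Cl2, 0 °C to rt, no DMAP, concentrate; (ii) 6 (3 equiv), NiCl2·6H2O (20 mol %), 4,4′,4″-tri-tert-butyl-2,2′:6′,2″-terpyridine (20 mol %), AgNO3 (0.3 equiv), NaI, DMF–THF, (+)Mg | (−)RVC, undivided cell, constant current until 6 and 7 are consumed, 30–35 °C; dilute aq. HCl work-up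
Reagents that add atoms: none
Why: Stage (i) is a carbodiimide activation run without base or acyl-transfer catalyst: the acidic, α-effect N–OH of 5 intercepts the O-acylisourea of 3 much faster than a neutral phenol can (the selectivity that lets N-hydroxyimide esters of other hydroxyphenyl-alkanoic acids be made with the phenol free), and 7 is used at once because it is a latent AB monomer. In stage (ii) the silver deposited from AgNO3 on the carbon cathode and the cathodically formed low-valent nickel pass one electron into the phthalimide unit of 6 and of 7, and N–O cleavage followed by decarboxylation gives two primary alkyl radicals (C17 from 6, C9 from 7). The terpyridine-bound nickel centre collects the two radicals one after the other, C(sp3)–C(sp3) reductive elimination from the dialkylnickel species forms C9–C10 of 8, and the magnesium anode supplies the electrons, so nothing in the cell is oxidised except the metal. The closest known reaction type is the nickel-electrocatalytic doubly decarboxylative cross-coupling of two primary redox-active esters, the reductive counterpart of the mixed Kolbe electrolysis. No ring is closed and no stereocentre is formed; what the step fixes instead is the chain length, 9 + 17 = 26 carbons, by the carbon count of 2 and 4, with no path to chain walking or homologation. The chemoselectivity needed is survival of phenol and ester: the 4-hydroxyphenyl ring is easily oxidised but inert at the mildly reducing working potential, the phthalimide anion is too weak a base to deprotonate a phenol, the alkyl ester is not addressed, and a catalyst charged as its hexahydrate is by nature tolerant of O–H groups. Cross-selectivity cannot come from the radicals, which are alike, so it comes from the threefold excess of the cheap 6, and the substrate secures the separation because the three possible coupling products carry zero, one and two phenolic OH groups and so differ widely in polarity.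

## Compound list

1 | tyrosol, 4-(2-hydroxyethyl)phenol | OCCc1ccc(O)cc1 | starting material
2 | sebacic acid, decanedioic acid | OC(=O)CCCCCCCCC(=O)O | starting material
3 | 10-[2-(4-hydroxyphenyl)ethoxy]-10-oxodecanoic acid | OC(=O)CCCCCCCCC(=O)OCCc1ccc(O)cc1 | intermediate
4 | stearic acid, octadecanoic acid | CCCCCCCCCCCCCCCCCC(=O)O | starting material
5 | N-hydroxyphthalimide | ON1C(=O)c2ccccc2C1=O | starting material
6 | 1,3-dioxoisoindolin-2-yl octadecanoate | CCCCCCCCCCCCCCCCCC(=O)ON1C(=O)c2ccccc2C1=O | intermediate
7 | 1,3-dioxoisoindolin-2-yl 2-(4-hydroxyphenyl)ethyl decanedioate | O=C(CCCCCCCCC(=O)OCCc1ccc(O)cc1)ON1C(=O)c2ccccc2C1=O | intermediate (not isolated)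
8 | 2-(4-hydroxyphenyl)ethyl hexacosanoate (achiral) | CCCCCCCCCCCCCCCCCCCCCCCCCC(=O)OCCc1ccc(O)cc1 | target

## Step count and least certain steps

Total step count: 3. Longest linear sequence: 2 (steps 1 and 3). Step 2 is a one-step side branch.

**Step 3 (key step).** Three processes are most likely to cut into it.
- Statistical homo-coupling, together with hydrodecarboxylation or β-hydride elimination at nickel, drains the radical derived from 7, because nothing electronic or steric sets the two partners apart.
- The waxy long-chain products may crystallise inside the pores of the carbon foam, which raises the cell voltage and passivates the cathode. This is the reason for the THF co-solvent and the slight warming.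
- Acyl groups may slowly transfer from the active esters to the phenolic oxygen as magnesium salts and imide anion build up.

Fallback (sets out from 3, returns at 8): the polarity of the electrolysis is reversed and the classical anodic mixed Kolbe coupling of the free acids is used. It needs neither nickel nor active esters, but it does need the phenol masked. 3 would be acetylated at the phenol (Ac2O, pyridine, aqueous quench) to 10-[2-(4-acetoxyphenyl)ethoxy]-10-oxodecanoic acid F1, whose ring should be about as hard to oxidise as an alkylbenzene. F1 and an excess of 4, partly neutralised with KOH, would be electrolysed at a smooth platinum anode at high current density, in warm methanol under a hydrocarbon layer. This would give 2-(4-acetoxyphenyl)ethyl hexacosanoate F2. Aminolysis of the aryl acetate with pyrrolidine in THF at room temperature, to which the alkyl ester is inert, leads back to 8.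

**Step 1.** The most likely problems are esterification at both carboxyl groups of 2 and a sluggish enzyme. The second carboxyl group of 3 is as good an acyl donor as the first, and a large excess of a diacid acidifies the surroundings of the lipase.

Fallback (sets out from 2, returns at 3): the diacid is differentiated before 1 is introduced.
- 2 would be converted into 10-(benzyloxy)-10-oxodecanoic acid F3 (benzyl alcohol, cat. TsOH, excess 2, toluene, water separator, separation by extraction).
- F3 would be joined to 1 by a Mitsunobu reaction (PPh3, DIAD, THF, 0 °C). Here the alcohol and not the acid is activated, and the carboxylic acid, as the more acidic pronucleophile, wins over the phenol. The product is benzyl 2-(4-hydroxyphenyl)ethyl decanedioate F4.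
- Hydrogenolysis (H2, Pd/C, EtOAc) would remove only the benzyl group, since the other ester is homobenzylic, and give 3.

**Step 2.** The most likely problems are O-to-N acyl migration in the O-acylisourea, which ties up part of the acid, and hydrolysis of the active ester during purification.

Fallback (sets out from 4, returns at 6): activation through the acid chloride instead of a carbodiimide. 4 would be converted with oxalyl chloride and cat. DMF in CH2Cl2 into octadecanoyl chloride F5, which would acylate 5 in the presence of Et3N at 0 °C to give 6.

## Further compounds

F1 | step 3 | 10-[2-(4-acetoxyphenyl)ethoxy]-10-oxodecanoic acid | CC(=O)Oc1ccc(CCOC(=O)CCCCCCCCC(=O)O)cc1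
F2 | step 3 | 2-(4-acetoxyphenyl)ethyl hexacosanoate | CCCCCCCCCCCCCCCCCCCCCCCCCC(=O)OCCc1ccc(OC(C)=O)cc1
F3 | step 1 | 10-(benzyloxy)-10-oxodecanoic acid | OC(=O)CCCCCCCCC(=O)OCc1ccccc1
F4 | step 1 | benzyl 2-(4-hydroxyphenyl)ethyl decanedioate | O=C(CCCCCCCCC(=O)OCCc1ccc(O)cc1)OCc1ccccc1
F5 | step 2 | octadecanoyl chloride | CCCCCCCCCCCCCCCCCC(=O)Cl
A1 | alternative 1 | hexacosanoic acid | CCCCCCCCCCCCCCCCCCCCCCCCCC(=O)O
A2 | alternative 1 | hexacosanoyl chloride | CCCCCCCCCCCCCCCCCCCCCCCCCC(=O)Cl
A3 | alternative 2 | 4-(2-bromoethyl)phenol | Oc1ccc(CCBr)cc1
A4 | alternative 2 | spiro[2.5]octa-4,7-dien-6-one | O=C1C=CC2(CC2)C=C1
A5 | alternative 3 | 2-(4-hydroxyphenyl)ethyl dec-9-enoate | C=CCCCCCCCC(=O)OCCc1ccc(O)cc1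
A6 | alternative 3 | octadec-1-ene | C=CCCCCCCCCCCCCCCCC
A7 | alternative 3 | 2-(4-hydroxyphenyl)ethyl hexacos-9-enoate (E/Z mixture) | CCCCCCCCCCCCCCCCC=CCCCCCCCC(=O)OCCc1ccc(O)cc1
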